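The flavanone is disconnected at the C2–C3 bond of ring C. An aryl diazomethyl ketone made from phloroacetophenone, whose ortho oxygen (the future O1) carries the ring B benzyl group, undergoes an enantioselective dirhodium-carbene 1,6-C–H insertion: the carbene carbon becomes C3, the benzylic methylene becomes C2, and ring C and the C2 stereocentre arise in one operation. The step exploits the O1–CH2–aryl methylene, whose C–H bonds are activated by O1 and by the para oxygen (O4') of ring B. The ring B catechol travels as two 1,1-dimethylallyl ethers, which later deliver both prenyl groups to C2' and C5' by a double Claisen rearrangement.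

Key step: step 6

Assumption: the absolute sense of induction of the chiral dirhodium carboxylate cannot be fixed on paper, so the prolinate antipode (from D- or L-proline) that delivers 2S is the one used; it is written below as Rh2(BSP)4, BSP = N-benzenesulfonylprolinate.

Step 1
Reactants: 1 2,4,6-trihydroxyacetophenone
Product: 2 1-[2-hydroxy-4,6-bis(triisopropylsilyloxy)phenyl]ethan-1-one
Conditions: TIPSCl (2.1 equiv), imidazole, DMF, 0 °C to rt
Reagents that add atoms: triisopropylsilyl chloride CC(C)[Si](Cl)(C(C)C)C(C)C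
Why: Imidazole-promoted silyl ether formation, in which the para hydroxyl and one of the two equivalent ortho hydroxyls should react while the last ortho hydroxyl is held in a hydrogen bond to the acetyl carbonyl and stays free for step 4.

Step 2
Reactants: 3 3,4-dihydroxybenzaldehyde; 4 tert-butyl 2-methylbut-3-en-2-yl carbonate
Product: 5 3,4-bis[(2-methylbut-3-en-2-yl)oxy]benzaldehyde
Conditions: Pd(PPh3)4 (5 mol %), 4 (3 equiv), THF, 0 °C to rt
Reagents that add atoms: none
Why: Decarboxylative Tsuji–Trost O-allylation, in which the zerovalent palladium catalyst ionises the carbonate to a 1,1-dimethylallyl palladium cation and tert-butoxide, and each phenoxide attacks the more substituted allyl terminus under kinetic control to give the tertiary ether.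

Step 3
Reactants: 5 3,4-bis[(2-methylbut-3-en-2-yl)oxy]benzaldehyde
Product: 6 {3,4-bis[(2-methylbut-3-en-2-yl)oxy]phenyl}methanol
Conditions: NaBH4, MeOH, 0 °C
Reagents that add atoms: none
Why: Borohydride reduction of the aryl aldehyde to the benzylic alcohol; the tertiary allyl aryl ethers are inert to hydride and the low temperature keeps them from rearranging.

Step 4
Reactants: 2 1-[2-hydroxy-4,6-bis(triisopropylsilyloxy)phenyl]ethan-1-one; 6 {3,4-bis[(2-methylbut-3-en-2-yl)oxy]phenyl}methanol
Product: 7 1-[2-({3,4-bis[(2-methylbut-3-en-2-yl)oxy]phenyl}methoxy)-4,6-bis(triisopropylsilyloxy)phenyl]ethan-1-one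
Conditions: PPh3, DIAD, THF, 0 °C to rt
Reagents that add atoms: none
Why: Mitsunobu etherification, in which the chelated but acidic phenol of 2 displaces the primary benzylic oxyphosphonium of 6 under neutral conditions that spare the silyl ethers and the acid- and heat-sensitive tertiary allyl ethers.

Step 5
Reactants: 7 1-[2-({3,4-bis[(2-methylbut-3-en-2-yl)oxy]phenyl}methoxy)-4,6-bis(triisopropylsilyloxy)phenyl]ethan-1-one
Product: 9 2-diazo-1-[2-({3,4-bis[(2-methylbut-3-en-2-yl)oxy]phenyl}methoxy)-4,6-bis(triisopropylsilyloxy)phenyl]ethan-1-one, via trifluoroacetyl ketone 8 (not isolated)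
Conditions: LiN(SiMe3)2, THF, −78 °C, then CF3CO2CH2CF3, aq. HCl work-up; crude 8, MsN3, Et3N, H2O, MeCN, rt
Reagents that add atoms: methanesulfonyl azide CS(=O)(=O)N=[N+]=[N-] (the two diazo nitrogens of 9); 2,2,2-trifluoroethyl trifluoroacetate O=C(OCC(F)(F)F)C(F)(F)F (the trifluoroacetyl group of 8 only, lost again on the way to 9)
Why: Detrifluoroacetylative Regitz diazo transfer, in which Claisen-type trifluoroacetylation of the kinetic lithium enolate activates the methyl group towards diazo transfer from the sulfonyl azide and the trifluoroacetyl group then leaves as its N-sulfonyl amide.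

Step 6
Reactants: 9 2-diazo-1-[2-({3,4-bis[(2-methylbut-3-en-2-yl)oxy]phenyl}methoxy)-4,6-bis(triisopropylsilyloxy)phenyl]ethan-1-one
Product: 10 (2S)-2-{3,4-bis[(2-methylbut-3-en-2-yl)oxy]phenyl}-5,7-bis(triisopropylsilyloxy)chroman-4-one
Conditions: Rh2(BSP)4 (2 mol %), CH2Cl2, 0 °C to rt, slow addition of 9
Reagents that add atoms: none
Why: The divalent rhodium dimer takes up the diazo carbon with loss of dinitrogen to give an electrophilic acyl carbene, which inserts into a C–H bond of the O1–CH2–aryl group through a three-centre, hydride-transfer-like transition state, so that the carbene carbon becomes C3 and the benzylic carbon becomes C2. The closest known reaction type is the chiral dirhodium carboxylate-catalysed intramolecular C–H insertion of ortho-alkoxyaryl diazoketones to chroman-4-ones. Ring C closes in the 1,6-insertion mode through a six-membered array (carbene carbon, C4, C4a, C8a, O1, C2); no other C–H bond lies within reach of a five- or six-membered transition state. The C2 stereocentre is set by the catalyst: the chiral prolinate ligands differentiate the two enantiotopic benzylic hydrogens, and replacement of the pro-S hydrogen with retention gives 2S. The step needs C–H insertion to win over oxonium ylide formation at O1 with Stevens [1,2]-benzyl shift and over cyclopropanation; in its favour, the methylene is doubly activated (O1 and the para-alkoxyaryl ring B), O1 is an aryl ether oxygen conjugated to the ketone and thus a poor ylide donor, the only alkenes are remote neopentyl-type vinyl groups that could be reached only through a macrocycle, and the second ortho oxygen carries a bulky silyl group.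

Step 7
Reactants: 10 (2S)-2-{3,4-bis[(2-methylbut-3-en-2-yl)oxy]phenyl}-5,7-bis(triisopropylsilyloxy)chroman-4-one
Product: 12 (2S)-2-[3,4-dihydroxy-2,5-bis(3-methylbut-2-en-1-yl)phenyl]-5,7-bis(triisopropylsilyloxy)chroman-4-one, via mono-Claisen phenol 11 (not isolated)
Conditions: toluene (degassed, base-washed glass), 110 °C
Reagents that add atoms: none
Why: Double aromatic Claisen rearrangement ([3,3]-sigmatropic), in which each 1,1-dimethylallyl ether has only one free ortho carbon (C5' for the 4'-ether, expected first, then C2' for the 3'-ether), the allyl unit arrives inverted as a prenyl group, tautomerisation frees the catechol, and C2 takes no part.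

Step 8
Reactants: 12 (2S)-2-[3,4-dihydroxy-2,5-bis(3-methylbut-2-en-1-yl)phenyl]-5,7-bis(triisopropylsilyloxy)chroman-4-one
Product: 13 sigmoidin A, (2S)-2-[3,4-dihydroxy-2,5-bis(3-methylbut-2-en-1-yl)phenyl]-5,7-dihydroxychroman-4-one
Conditions: Bu4NF, AcOH, THF, 0 °C, argon
Reagents that add atoms: none
Why: Fluoride-mediated cleavage of the two aryl silyl ethers, buffered with acetic acid so that no free phenoxide opens ring C to the chalcone (which would racemise C2) or lets the catechol oxidise.

Compound list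
1 | 2,4,6-trihydroxyacetophenone | CC(=O)c1c(O)cc(O)cc1O | starting material
2 | 1-[2-hydroxy-4,6-bis(triisopropylsilyloxy)phenyl]ethan-1-one | CC(=O)c1c(O)cc(O[Si](C(C)C)(C(C)C)C(C)C)cc1O[Si](C(C)C)(C(C)C)C(C)C | intermediate
3 | 3,4-dihydroxybenzaldehyde | O=Cc1ccc(O)c(O)c1 | starting material
4 | tert-butyl 2-methylbut-3-en-2-yl carbonate | C=CC(C)(C)OC(=O)OC(C)(C)C | starting material
5 | 3,4-bis[(2-methylbut-3-en-2-yl)oxy]benzaldehyde | O=Cc1ccc(OC(C)(C)C=C)c(OC(C)(C)C=C)c1 | intermediate
6 | {3,4-bis[(2-methylbut-3-en-2-yl)oxy]phenyl}methanol | OCc1ccc(OC(C)(C)C=C)c(OC(C)(C)C=C)c1 | intermediate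
7 | 1-[2-({3,4-bis[(2-methylbut-3-en-2-yl)oxy]phenyl}methoxy)-4,6-bis(triisopropylsilyloxy)phenyl]ethan-1-one | CC(=O)c1c(OCc2ccc(OC(C)(C)C=C)c(OC(C)(C)C=C)c2)cc(O[Si](C(C)C)(C(C)C)C(C)C)cc1O[Si](C(C)C)(C(C)C)C(C)C | intermediate
8 | 4,4,4-trifluoro-1-[2-({3,4-bis[(2-methylbut-3-en-2-yl)oxy]phenyl}methoxy)-4,6-bis(triisopropylsilyloxy)phenyl]butane-1,3-dione (trifluoroacetyl ketone) | O=C(CC(=O)C(F)(F)F)c1c(OCc2ccc(OC(C)(C)C=C)c(OC(C)(C)C=C)c2)cc(O[Si](C(C)C)(C(C)C)C(C)C)cc1O[Si](C(C)C)(C(C)C)C(C)C | intermediate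
9 | 2-diazo-1-[2-({3,4-bis[(2-methylbut-3-en-2-yl)oxy]phenyl}methoxy)-4,6-bis(triisopropylsilyloxy)phenyl]ethan-1-one | [N-]=[N+]=CC(=O)c1c(OCc2ccc(OC(C)(C)C=C)c(OC(C)(C)C=C)c2)cc(O[Si](C(C)C)(C(C)C)C(C)C)cc1O[Si](C(C)C)(C(C)C)C(C)C | intermediate
10 | (2S)-2-{3,4-bis[(2-methylbut-3-en-2-yl)oxy]phenyl}-5,7-bis(triisopropylsilyloxy)chroman-4-one | C=CC(C)(C)Oc1ccc([C@@H]2CC(=O)c3c(O[Si](C(C)C)(C(C)C)C(C)C)cc(O[Si](C(C)C)(C(C)C)C(C)C)cc3O2)cc1OC(C)(C)C=C | intermediate
11 | (2S)-2-{4-hydroxy-3-[(2-methylbut-3-en-2-yl)oxy]-5-(3-methylbut-2-en-1-yl)phenyl}-5,7-bis(triisopropylsilyloxy)chroman-4-one (mono-Claisen phenol) | CC(C)=CCc1cc([C@@H]2CC(=O)c3c(O[Si](C(C)C)(C(C)C)C(C)C)cc(O[Si](C(C)C)(C(C)C)C(C)C)cc3O2)cc(OC(C)(C)C=C)c1O | intermediate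
12 | (2S)-2-[3,4-dihydroxy-2,5-bis(3-methylbut-2-en-1-yl)phenyl]-5,7-bis(triisopropylsilyloxy)chroman-4-one | CC(C)=CCc1cc([C@@H]2CC(=O)c3c(O[Si](C(C)C)(C(C)C)C(C)C)cc(O[Si](C(C)C)(C(C)C)C(C)C)cc3O2)c(CC=C(C)C)c(O)c1O | intermediate
13 | sigmoidin A, (2S)-2-[3,4-dihydroxy-2,5-bis(3-methylbut-2-en-1-yl)phenyl]-5,7-dihydroxychroman-4-one | CC(C)=CCc1cc([C@@H]2CC(=O)c3c(O)cc(O)cc3O2)c(CC=C(C)C)c(O)c1O | target

Total step count: 8
Longest linear sequence: 7 steps (3 → 5 → 6 → 7 → 9 → 10 → 12 → 13; steps 2 to 8)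

The three steps most likely to fail

1. Step 6. The carbene may be captured by the lone pair of O1 to give an oxonium ylide that undergoes a Stevens [1,2]-benzyl shift with ring contraction instead of C–H insertion, and the chiral carboxylate may discriminate the two enantiotopic benzylic hydrogens only weakly. The fallback sets out from 7 and comes back to the route at 10; it still closes ring C at C2–C3 but through a cation instead of a carbene. O-Acetylation of the potassium enolate of 7 (KN(SiMe3)2, Ac2O, THF, −78 °C) should give the enol acetate F1. Oxidative C–H cleavage with DDQ (2,6-dichloropyridine, LiClO4, 4 Å molecular sieves, ClCH2CH2Cl, rt) should take a hydride from the electron-rich benzylic position; the aryl-stabilised oxocarbenium ion is then trapped by the enol acetate in a 6-endo Mukaiyama-type closure to give the racemic flavanone F2. Kinetic resolution by asymmetric transfer hydrogenation (RhCl(C5Me5)(TsDPEN), HCO2H/Et3N, EtOAc, rt, stopped near half conversion, with the ligand antipode that reduces the 2R ketone faster) should convert the 2R enantiomer into the cis-flavan-4-ol F3, which is separated, and return the unreacted 2S ketone, which is 10.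

2. Step 7. The 3'-ether must deliver its allyl unit to the crowded C2' between the chromanone and O3'. Loss of isoprene by elimination, migration through the ipso carbon C4' to C6' (para-Claisen course) or partial racemisation at C2 through the freshly formed para-hydroxybenzyl ether may compete on this late intermediate. The fallback sets out from 5 and comes back to the route at 13; it moves the rearrangement to the start, where C2 of the arene is flanked only by a formyl group, and carries true prenyl groups under silyl protection. Heating 5 (toluene, 110 °C) should give 3,4-dihydroxy-2,5-bis(3-methylbut-2-en-1-yl)benzaldehyde F4. TBSCl and imidazole (DMF, rt) should give the bis(tert-butyldimethylsilyl) ether F5, and NaBH4 (MeOH, 0 °C) the benzylic alcohol F6. Mitsunobu coupling of F6 with 2 (PPh3, DIAD, THF) should give the aryl benzyl ether F7. The diazo transfer of step 5 then leads through the trifluoroacetyl ketone F8 to the diazoketone F9, and the dirhodium-catalysed C–H insertion of step 6 should give the fully silylated (2S)-flavanone F10. Bu4NF/AcOH (THF, 0 °C) removes all four silyl groups and gives 13.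

3. Step 2. The second etherification next to the first bulky tertiary ether may stall, and the palladium catalyst may re-ionise the tertiary ether para to the formyl group and equilibrate it to the linear prenyl ether. The fallback sets out from 3 and comes back to the route at 5; it builds the tertiary ethers by substitution and reduction instead of allyl-palladium chemistry. Copper-catalysed propargylation of 3 with 3-chloro-3-methylbut-1-yne (DBU, CuCl2 cat., MeCN, 0 °C) should give 3,4-bis[(2-methylbut-3-yn-2-yl)oxy]benzaldehyde F11. Lindlar-type semihydrogenation (H2, Pd/CaCO3 poisoned with Pb(OAc)2, quinoline, EtOAc, rt) should stop at the alkene stage and give 5.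

Further compounds
F1 | step 6 | 1-[2-({3,4-bis[(2-methylbut-3-en-2-yl)oxy]phenyl}methoxy)-4,6-bis(triisopropylsilyloxy)phenyl]ethenyl acetate (enol acetate) | C=C(OC(C)=O)c1c(OCc2ccc(OC(C)(C)C=C)c(OC(C)(C)C=C)c2)cc(O[Si](C(C)C)(C(C)C)C(C)C)cc1O[Si](C(C)C)(C(C)C)C(C)C
F2 | step 6 | racemic 2-{3,4-bis[(2-methylbut-3-en-2-yl)oxy]phenyl}-5,7-bis(triisopropylsilyloxy)chroman-4-one | C=CC(C)(C)Oc1ccc(C2CC(=O)c3c(O[Si](C(C)C)(C(C)C)C(C)C)cc(O[Si](C(C)C)(C(C)C)C(C)C)cc3O2)cc1OC(C)(C)C=C
F3 | step 6 | (2R,4R)-2-{3,4-bis[(2-methylbut-3-en-2-yl)oxy]phenyl}-5,7-bis(triisopropylsilyloxy)chroman-4-ol (cis-flavan-4-ol) | C=CC(C)(C)Oc1ccc([C@H]2C[C@@H](O)c3c(O[Si](C(C)C)(C(C)C)C(C)C)cc(O[Si](C(C)C)(C(C)C)C(C)C)cc3O2)cc1OC(C)(C)C=C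
F4 | step 7 | 3,4-dihydroxy-2,5-bis(3-methylbut-2-en-1-yl)benzaldehyde | CC(C)=CCc1cc(C=O)c(CC=C(C)C)c(O)c1O
F5 | step 7 | 3,4-bis(tert-butyldimethylsilyloxy)-2,5-bis(3-methylbut-2-en-1-yl)benzaldehyde | CC(C)=CCc1cc(C=O)c(CC=C(C)C)c(O[Si](C)(C)C(C)(C)C)c1O[Si](C)(C)C(C)(C)C
F6 | step 7 | [3,4-bis(tert-butyldimethylsilyloxy)-2,5-bis(3-methylbut-2-en-1-yl)phenyl]methanol | CC(C)=CCc1cc(CO)c(CC=C(C)C)c(O[Si](C)(C)C(C)(C)C)c1O[Si](C)(C)C(C)(C)C
F7 | step 7 | 1-[2-{[3,4-bis(tert-butyldimethylsilyloxy)-2,5-bis(3-methylbut-2-en-1-yl)phenyl]methoxy}-4,6-bis(triisopropylsilyloxy)phenyl]ethan-1-one | CC(=O)c1c(OCc2cc(CC=C(C)C)c(O[Si](C)(C)C(C)(C)C)c(O[Si](C)(C)C(C)(C)C)c2CC=C(C)C)cc(O[Si](C(C)C)(C(C)C)C(C)C)cc1O[Si](C(C)C)(C(C)C)C(C)C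
F8 | step 7 | 4,4,4-trifluoro-1-[2-{[3,4-bis(tert-butyldimethylsilyloxy)-2,5-bis(3-methylbut-2-en-1-yl)phenyl]methoxy}-4,6-bis(triisopropylsilyloxy)phenyl]butane-1,3-dione | O=C(CC(=O)C(F)(F)F)c1c(OCc2cc(CC=C(C)C)c(O[Si](C)(C)C(C)(C)C)c(O[Si](C)(C)C(C)(C)C)c2CC=C(C)C)cc(O[Si](C(C)C)(C(C)C)C(C)C)cc1O[Si](C(C)C)(C(C)C)C(C)C
F9 | step 7 | 2-diazo-1-[2-{[3,4-bis(tert-butyldimethylsilyloxy)-2,5-bis(3-methylbut-2-en-1-yl)phenyl]methoxy}-4,6-bis(triisopropylsilyloxy)phenyl]ethan-1-one | [N-]=[N+]=CC(=O)c1c(OCc2cc(CC=C(C)C)c(O[Si](C)(C)C(C)(C)C)c(O[Si](C)(C)C(C)(C)C)c2CC=C(C)C)cc(O[Si](C(C)C)(C(C)C)C(C)C)cc1O[Si](C(C)C)(C(C)C)C(C)C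
F10 | step 7 | (2S)-2-[3,4-bis(tert-butyldimethylsilyloxy)-2,5-bis(3-methylbut-2-en-1-yl)phenyl]-5,7-bis(triisopropylsilyloxy)chroman-4-one | CC(C)=CCc1cc([C@@H]2CC(=O)c3c(O[Si](C(C)C)(C(C)C)C(C)C)cc(O[Si](C(C)C)(C(C)C)C(C)C)cc3O2)c(CC=C(C)C)c(O[Si](C)(C)C(C)(C)C)c1O[Si](C)(C)C(C)(C)C
F11 | step 2 | 3,4-bis[(2-methylbut-3-yn-2-yl)oxy]benzaldehyde | O=Cc1ccc(OC(C)(C)C#C)c(OC(C)(C)C#C)c1
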